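Cupressuflavone is traced back to a symmetric biphenyl whose axis never has to be made by aryl–aryl coupling. Each ring A is a phloroglucinol in which C8 (and C8'') sits between the oxygens on C7 and C8a and para to the C5 oxygen. That is the pattern produced when a 6-alkyl-4-methoxy-2-pyranone is opened by methoxide and recloses by Claisen condensation. In one operation the key step therefore turns both lactone rings of 1,2-bis(4-methoxy-2-oxo-2H-pyran-6-yl)ethane into the two ring A arenes, the CH2–CH2 link becoming the C8–C8'' bond. The precursor is the oxidative dimer of triacetic lactone methyl ether; rings C and B follow by acetylation, aroylation and cyclodehydration.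

Key step: step 3

Remark: the target SMILES carries no axial descriptor, so racemic cupressuflavone is the goal; the configurationally stable 8,8'' axis becomes stereogenic without control in step 4.
Remark: in the ring-opened intermediate 6 the enoate double bonds are E by the CIP rules although ester and keto chain are cis, and each Claisen closure is 6-(enolendo)-exo-trig; the route uses these descriptors.

Step 1
Reactants: 1 triacetic lactone (4-hydroxy-6-methyl-2H-pyran-2-one); 2 dimethyl sulfate
Product: 3 4-methoxy-6-methyl-2H-pyran-2-one
Conditions: Me2SO4 (1.2 equiv), K2CO3 (1.5 equiv), acetone, reflux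
Reagents that add atoms: dimethyl sulfate, COS(=O)(=O)OC
Why: Williamson-type O-methylation of the vinylogous acid, for which Me2SO4 with K2CO3 in acetone is the standard way to the 4-methoxy-2-pyranone rather than the isomeric 2-methoxy-4-pyranone.

Step 2
Reactants: 3 4-methoxy-6-methyl-2H-pyran-2-one (two molecules)
Product: 5 1,2-bis(4-methoxy-2-oxo-2H-pyran-6-yl)ethane, via lithium dienolate 4 (not isolated)
Conditions: LiN(SiMe3)2 (1.05 equiv), THF, −78 °C; then CuCl2 (1.1 equiv), DMF, −78 °C to rt
Reagents that add atoms: none
Why: Lateral deprotonation of the 6-methyl group gives the extended ester enolate, and one-electron oxidation by divalent copper (oxidative enolate homocoupling) should join two units at the exocyclic carbon, the only coupling site that keeps the 2-pyranone conjugation intact.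

Step 3
Reactants: 5 1,2-bis(4-methoxy-2-oxo-2H-pyran-6-yl)ethane
Product: 7 4,4'-dimethoxybiphenyl-2,2',6,6'-tetraol, via ring-opened diketo diester 6 (not isolated)
Conditions: NaOMe (8 equiv), MeOH (degassed), 100 °C (sealed vessel), Ar; then 2 M HCl, 0 °C
Reagents that add atoms: none
Why: Methoxide adds to each lactone carbonyl and opens the ring to a methyl 3-methoxy-5-oxoalk-2-enoate whose ester and keto chain stay cis across C2=C3 (E by the CIP rules, because OMe outranks CH2), so that 6 is the doubly opened form; the conjugated C4 enolate equilibrates with the enolate at the tether CH2, which adds to the ester carbonyl, expels methoxide and tautomerises to the resorcinolate. The closest known reaction is the methoxide-induced conversion of 4-methoxy-6-methyl-2-pyranone into 5-methoxyresorcinol, an intramolecular Claisen (Dieckmann-type) ring transformation; here it runs twice in one molecule with the two carbons of one tether as nucleophiles, so the existing CH2–CH2 bond becomes the biaryl bond and no aryl–aryl bond has to be formed. Each ring A closes in a 6-(enolendo)-exo-trig mode, since both enolate carbons lie inside the new ring, which is a favoured closure for six-membered rings. No stereocentre arises. The step needs chemoselectivity for the six-ring Claisen over a five-ring aldol between the two ketones of 6 and over seven-ring acylation by the distal tether carbon: the aldol is reversible, the ketone carbonyls rest as their conjugated enolates, the first aromatisation removes the 1,4-diketone, and only the Claisen path ends in a phenoxide that cannot revert. Methoxide in methanol matches both the ester and the enol ether, so transesterification and addition–elimination at C3 are degenerate, and the constitution alone places the surviving methoxy group para to the axis with a hydroxyl on either side of it.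

Step 4
Reactants: 7 4,4'-dimethoxybiphenyl-2,2',6,6'-tetraol; 8 acetonitrile
Product: 10 3,3'-diacetyl-4,4'-dimethoxybiphenyl-2,2',6,6'-tetraol, via bis-ketiminium dichloride 9 (not isolated)
Conditions: MeCN (6 equiv), ZnCl2, HCl (g), Et2O, 0 °C; then H2O, 100 °C
Reagents that add atoms: acetonitrile, CC#N; water, O
Why: Houben–Hoesch acylation, in which the nitrilium electrophile attacks the only kind of free ring position (ortho to OH and OMe, para to the second OH, the two CH of each ring being equivalent), the iminium salt protects each ring from a second acylation, and hydrolysis should give the methyl ketone.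

Step 5
Reactants: 10 3,3'-diacetyl-4,4'-dimethoxybiphenyl-2,2',6,6'-tetraol; 11 4-methoxybenzoyl chloride
Product: 13 1,1'-(2,2',6,6'-tetrahydroxy-4,4'-dimethoxybiphenyl-3,3'-diyl)bis[3-(4-methoxyphenyl)propane-1,3-dione], via hexalithium polyanion 12 (not isolated)
Conditions: LiN(SiMe3)2 (8.5 equiv), THF, −78 to −10 °C; then 4-MeOC6H4COCl (2.1 equiv), −78 °C to rt; 1 M HCl
Reagents that add atoms: 4-methoxybenzoyl chloride, COc1ccc(cc1)C(=O)Cl
Why: Crossed Claisen C-aroylation of the polylithiated hydroxyacetophenone (the direct form of the Baker–Venkataraman route to ring A hydroxylated flavones), in which the enolate carbon is the most nucleophilic site, the extra base takes up the acidity of the diketone, and an ester formed at the chelated ortho oxygen would shift to carbon under the same conditions.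

Step 6
Reactants: 13 1,1'-(2,2',6,6'-tetrahydroxy-4,4'-dimethoxybiphenyl-3,3'-diyl)bis[3-(4-methoxyphenyl)propane-1,3-dione]
Product: 14 7,7''-dihydroxy-5,5''-dimethoxy-2,2''-bis(4-methoxyphenyl)-4H,4''H-[8,8''-bichromene]-4,4''-dione
Conditions: H2SO4 (cat.), AcOH, 95 °C
Reagents that add atoms: none
Why: Acid-catalysed cyclodehydration of the 2-hydroxyaryl 1,3-diketone to the 4-pyranone ring C, which can only close onto the hydroxyl next to the biaryl axis because the other position ortho to the diketone carries the methoxy group, so the 8,8'' linkage is fixed.

Step 7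
Reactants: 14 7,7''-dihydroxy-5,5''-dimethoxy-2,2''-bis(4-methoxyphenyl)-4H,4''H-[8,8''-bichromene]-4,4''-dione
Product: 15 cupressuflavone (racemic)
Conditions: BBr3 (12 equiv), CH2Cl2, −78 °C to rt; then MeOH, H2O
Reagents that add atoms: none
Why: Lewis acid cleavage of the four aryl methyl ethers with BBr3, the peri 5-methoxy groups going first through chelation to the C4 carbonyl, under anhydrous conditions that should not open ring C and so avoid a Wessely–Moser shift of the axis from C8 to C6.

Compound list
1 | triacetic lactone (4-hydroxy-6-methyl-2H-pyran-2-one) | Cc1cc(O)cc(=O)o1 | starting material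
2 | dimethyl sulfate | COS(=O)(=O)OC | starting material
3 | 4-methoxy-6-methyl-2H-pyran-2-one | Cc1cc(OC)cc(=O)o1 | intermediate
4 | lithium 4-methoxy-6-methylidene-6H-pyran-2-olate (lithium dienolate of 3; not isolated) | [Li+].[O-]C1=CC(OC)=CC(=C)O1 | intermediate
5 | 1,2-bis(4-methoxy-2-oxo-2H-pyran-6-yl)ethane | COc1cc(CCc2cc(OC)cc(=O)o2)oc(=O)c1 | intermediate
6 | dimethyl (2E,10E)-3,10-dimethoxy-5,8-dioxododeca-2,10-dienedioate (ring-opened diketo diester; not isolated) | COC(=O)/C=C(OC)\CC(=O)CCC(=O)C/C(OC)=C\C(=O)OC | intermediate
7 | 4,4'-dimethoxybiphenyl-2,2',6,6'-tetraol | COc1cc(O)c(-c2c(O)cc(OC)cc2O)c(O)c1 | intermediate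
8 | acetonitrile | CC#N | starting material
9 | 1,1'-(2,2',6,6'-tetrahydroxy-4,4'-dimethoxybiphenyl-3,3'-diyl)bis(ethan-1-iminium) dichloride (bis-ketiminium dichloride; not isolated) | CC(=[NH2+])c1c(O)c(-c2c(O)cc(OC)c(C(C)=[NH2+])c2O)c(O)cc1OC.[Cl-].[Cl-] | intermediate
10 | 3,3'-diacetyl-4,4'-dimethoxybiphenyl-2,2',6,6'-tetraol | CC(=O)c1c(O)c(-c2c(O)cc(OC)c(C(C)=O)c2O)c(O)cc1OC | intermediate
11 | 4-methoxybenzoyl chloride | COc1ccc(cc1)C(=O)Cl | starting material
12 | hexalithium salt of 10 (four phenoxides, two enolates; not isolated) | [Li+].[Li+].[Li+].[Li+].[Li+].[Li+].C=C([O-])c1c([O-])c(-c2c([O-])cc(OC)c(C(=C)[O-])c2[O-])c([O-])cc1OC | intermediate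
13 | 1,1'-(2,2',6,6'-tetrahydroxy-4,4'-dimethoxybiphenyl-3,3'-diyl)bis[3-(4-methoxyphenyl)propane-1,3-dione] | COc1ccc(cc1)C(=O)CC(=O)c1c(O)c(-c2c(O)cc(OC)c(C(=O)CC(=O)c3ccc(OC)cc3)c2O)c(O)cc1OC | intermediate
14 | 7,7''-dihydroxy-5,5''-dimethoxy-2,2''-bis(4-methoxyphenyl)-4H,4''H-[8,8''-bichromene]-4,4''-dione (cupressuflavone 5,5'',4',4'''-tetramethyl ether) | O=c1cc(-c2ccc(OC)cc2)oc2c(-c3c(O)cc(OC)c4c(=O)cc(-c5ccc(OC)cc5)oc34)c(O)cc(OC)c12 | intermediate
15 | cupressuflavone (5,5'',7,7''-tetrahydroxy-2,2''-bis(4-hydroxyphenyl)-4H,4''H-[8,8''-bichromene]-4,4''-dione, racemic about the axis) | O=c1cc(-c2ccc(O)cc2)oc2c(-c3c(O)cc(O)c4c(=O)cc(-c5ccc(O)cc5)oc34)c(O)cc(O)c12 | target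

Total step count: 7. Longest linear sequence: 7 steps (1 to 15).

Steps most likely to fail

Step 3. Once both lactones are open the chain is a 1,4-diketone, and aldol closure of the C4 enolate of one half onto the ketone of the other (five-membered ring, then dehydration) may outrun the Claisen closures. The second Claisen closure may also stall after the first arene has formed, and the half-converted aryl ketone would then condense with its ortho hydroxyl to a benzofuran on acidification. The fallback builds the same biphenyl by established steps. It sets out from 3, which the single ring transformation (NaOMe, MeOH, heat) should convert into 5-methoxyresorcinol F1. Protection with MOMCl and i-Pr2NEt in CH2Cl2 should give 1-methoxy-3,5-bis(methoxymethoxy)benzene F2. Directed ortho-lithiation with n-BuLi in THF at 0 °C at the carbon between the two methoxymethoxy groups, followed by oxidative homocoupling of the aryllithium with anhydrous FeCl3, should give 4,4'-dimethoxy-2,2',6,6'-tetrakis(methoxymethoxy)biphenyl F3. Acetal cleavage with HCl in MeOH at 50 °C returns to the route at 7.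

Step 2. Electron transfer from the ambident dienolate may be followed by bond formation at ring carbon C3 or C5 instead of the exocyclic carbon, or by chlorine transfer from CuCl2 to carbon. The base may also partly metalate C3. Each of these diverts material from the tail-to-tail dimer. The fallback replaces the oxidative coupling by a polar alkylation. It sets out from 3, which Wohl–Ziegler bromination (NBS, cat. dibenzoyl peroxide, PhCF3, reflux) should convert into 6-(bromomethyl)-4-methoxy-2H-pyran-2-one F4. The lithium dienolate 4, made from a second portion of 3 with LiN(SiMe3)2 in THF at −78 °C, is then added to F4 at −78 °C, and SN2 displacement of bromide returns to the route at 5.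

Step 5. The hexalithiated salt may precipitate or enolise incompletely in THF, so that acylation falls on the unhindered phenoxide oxygen para to the ketone, or a second aroyl group adds at the same carbon. Either gives mixtures of esters and triketones in place of the bis-diketone. The fallback builds ring C through the chalcone. It sets out from 10, which Claisen–Schmidt condensation with 4-methoxybenzaldehyde (KOH, EtOH–H2O, rt) should convert into (2E,2'E)-1,1'-(2,2',6,6'-tetrahydroxy-4,4'-dimethoxybiphenyl-3,3'-diyl)bis[3-(4-methoxyphenyl)prop-2-en-1-one] F5. Oxidative cyclisation of the 2'-hydroxychalcone units with catalytic I2 in DMSO at 130 °C returns to the route at 14, bypassing 13 and step 6.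

Further compounds
F1 | step 3 | 5-methoxybenzene-1,3-diol (5-methoxyresorcinol) | COc1cc(O)cc(O)c1
F2 | step 3 | 1-methoxy-3,5-bis(methoxymethoxy)benzene | COCOc1cc(OC)cc(OCOC)c1
F3 | step 3 | 4,4'-dimethoxy-2,2',6,6'-tetrakis(methoxymethoxy)biphenyl | COCOc1cc(OC)cc(OCOC)c1-c1c(OCOC)cc(OC)cc1OCOC
F4 | step 2 | 6-(bromomethyl)-4-methoxy-2H-pyran-2-one | COc1cc(CBr)oc(=O)c1
F5 | step 5 | (2E,2'E)-1,1'-(2,2',6,6'-tetrahydroxy-4,4'-dimethoxybiphenyl-3,3'-diyl)bis[3-(4-methoxyphenyl)prop-2-en-1-one] | COc1ccc(/C=C/C(=O)c2c(O)c(-c3c(O)cc(OC)c(C(=O)/C=C/c4ccc(OC)cc4)c3O)c(O)cc2OC)cc1
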